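Ring A (C7, C8, C15, C14, C13, C12; locants defined below) carries oxygen at C13 and C15 in a 1,3-relationship next to the quaternary carbon C12 that it shares with rings B and C: the imprint of a 1-alkoxy-3-silyloxybutadiene. An endo Diels–Alder reaction of such a diene with an (S)-5-silyloxy-2-alkylcyclopent-2-enone forms the C7–C8 and C12–C13 bonds, ring A, the cis-hydrindane and the stereocentres C7, C12 and C13 in one operation; the C5 silyloxy group steers the diene face and later becomes the ring-B ketone. The dienophile's side chain is an N-allylformamide whose allyl arm closes ring C by B-alkyl Suzuki coupling; Saegusa oxidation then gives the enone.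

Key step: step 8

Locants (fawcettimine type, used for all bicyclic and tricyclic compounds): N–C1H2–C2H2–C3H=C4; C5 ketone; C6H2; C7H ring fusion; C8H2; C15 (methyl C16 and oxygen); C14H2; C13H (oxygen); C12 quaternary; C11H2–C10H2–C9H2–N. Ring A: C7, C8, C15, C14, C13, C12. Ring B: C4, C5, C6, C7, C12. Ring C: N, C1, C2, C3, C4, C12, C11, C10, C9. The target is 7S, 12S, 13S, 15S with an E C3=C4 bond.

Remark (assumption): compounds 1, 3, 10 and 11 are taken as purchased; 1 is the (S) enantiomer of the common 4-silyloxycyclopentenone building block.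

Step 1
Reactants: 1 (S)-4-(tert-butyldimethylsilyloxy)cyclopent-2-en-1-one
Product: 2 (S)-4-(tert-butyldimethylsilyloxy)-2-iodocyclopent-2-en-1-one
Conditions: I2, pyridine/CH2Cl2, 0 °C to rt
Reagents that add atoms: iodine, [I][I]
Why: Pyridine-mediated α-iodination of an enone (conjugate addition of pyridine, iodination of the enolate, elimination), a standard transformation of 4-silyloxycyclopentenones that does not touch the C4 stereocentre.

Step 2
Reactants: 3 N,N-diallylformamide; 2 (S)-4-(tert-butyldimethylsilyloxy)-2-iodocyclopent-2-en-1-one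
Product: 5 (S)-2-[3-(N-allylformamido)propyl]-4-(tert-butyldimethylsilyloxy)cyclopent-2-en-1-one, via B-alkyl-9-BBN adduct 4 (not isolated)
Conditions: 3 (3 equiv), 9-BBN, THF, 0 °C to rt; then 2, PdCl2(dppf), AsPh3, Cs2CO3, DMF/H2O, rt
Reagents that add atoms: none
Why: Anti-Markovnikov hydroboration of one allyl arm (3 in excess so that mono-hydroboration dominates) followed by B-alkyl Suzuki–Miyaura coupling with the α-iodoenone at room temperature, conditions mild enough to keep the base-sensitive γ-silyloxy enone intact.

Step 3
Reactants: 5 (S)-2-[3-(N-allylformamido)propyl]-4-(tert-butyldimethylsilyloxy)cyclopent-2-en-1-one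
Product: 6 (4S)-2-[3-(N-allylformamido)propyl]-4-(tert-butyldimethylsilyloxy)-2,3-epoxycyclopentan-1-one (epoxide trans to the silyloxy group)
Conditions: t-BuOOH, benzyltrimethylammonium hydroxide (cat.), THF, 0 °C
Reagents that add atoms: tert-butyl hydroperoxide, CC(C)(C)OO
Why: Weitz–Scheffer nucleophilic epoxidation of the enone, the hydroperoxide adding to the β-carbon anti to the silyloxy group; the epoxide configuration is immaterial because both of its carbons become trigonal in steps 4 and 5.

Step 4
Reactants: 6 (4S)-2-[3-(N-allylformamido)propyl]-4-(tert-butyldimethylsilyloxy)-2,3-epoxycyclopentan-1-one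
Product: 8 (1S,5S)-2-[3-(N-allylformamido)propyl]-5-(tert-butyldimethylsilyloxy)cyclopent-2-en-1-ol, via epoxy hydrazone 7 (not isolated)
Conditions: N2H4·H2O, AcOH (cat.), MeOH, 0 °C to rt, under N2
Reagents that add atoms: none
Why: Wharton transposition: the epoxy hydrazone fragments with loss of N2 to the allylic alcohol with the double bond moved to the former carbonyl carbon, the C–O bond of the carbinol and the silyloxy stereocentre being retained.

Step 5
Reactants: 8 (1S,5S)-2-[3-(N-allylformamido)propyl]-5-(tert-butyldimethylsilyloxy)cyclopent-2-en-1-ol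
Product: 9 (S)-2-[3-(N-allylformamido)propyl]-5-(tert-butyldimethylsilyloxy)cyclopent-2-en-1-one
Conditions: Dess–Martin periodinane, CH2Cl2, 0 °C to rt
Reagents that add atoms: none
Why: Dess–Martin oxidation of the allylic alcohol under non-basic conditions gives the α′-silyloxy enone without epimerising the stereocentre that is now α to the carbonyl group and keeps the S descriptor.

Step 6
Reactants: 10 but-3-yn-2-one; 11 4-methoxybenzyl alcohol
Product: 12 (E)-4-[(4-methoxybenzyl)oxy]but-3-en-2-one
Conditions: DABCO (cat.), CH2Cl2, 0 °C to rt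
Reagents that add atoms: none
Why: Amine-catalysed oxa-Michael addition of the alcohol to the ynone, which gives the (E)-β-alkoxy enone as the thermodynamic isomer.

Step 7
Reactants: 12 (E)-4-[(4-methoxybenzyl)oxy]but-3-en-2-one
Product: 13 (E)-1-[(4-methoxybenzyl)oxy]-3-(trimethylsilyloxy)buta-1,3-diene
Conditions: Me3SiOTf, Et3N, Et2O, 0 °C
Reagents that add atoms: trimethylsilyl trifluoromethanesulfonate, C[Si](C)(C)OS(=O)(=O)C(F)(F)F
Why: Soft enolisation of the methyl ketone with silyl triflate and amine (standard synthesis of 1-alkoxy-3-silyloxybutadienes) with retention of the E enol ether.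

Step 8
Reactants: 9 (S)-2-[3-(N-allylformamido)propyl]-5-(tert-butyldimethylsilyloxy)cyclopent-2-en-1-one; 13 (E)-1-[(4-methoxybenzyl)oxy]-3-(trimethylsilyloxy)buta-1,3-diene
Product: 14 cis-fused ring A/B Diels–Alder adduct (C4 ketone; 5-OTBS; 13-OPMB; C14=C15 trimethylsilyl enol ether; C12 side chain)
Conditions: 13 (3 equiv), CH2Cl2, 12 kbar, 40 °C, no Lewis acid; volatiles removed, no aqueous work-up
Reagents that add atoms: none
Why: Concerted but asynchronous normal-electron-demand [4+2] cycloaddition (Diels–Alder reaction; closest precedent: pressure-promoted additions of 1-alkoxy-3-silyloxybutadienes to 2-alkylcycloalkenones), run without Lewis acid so that the allylic C13–OPMB bond of the adduct does not ionise. Ring A closes in one suprafacial six-membered (4π+2π) event, the nucleophilic CH2 terminus of the diene (C8) bonding to the enone β-carbon C7 and the oxygenated terminus (C13) to the α-carbon C12, as the matched polarisation of both partners demands. C7 and C12 emerge cis (cis-hydrindane) because the ring alkene adds suprafacially, and the quaternary C12 is created with its chain already in place. C13 is controlled by the endo transition state (ring-B carbons C4 and C6 under the diene) combined with the E geometry of the diene, which places O13 cis to C4. The absolute sense is controlled by the (S)-C5 silyloxy group, which sits in the endo region facing the inner diene carbons and so forces bonding to the opposite enone face. The step needs regio-, endo- and π-facial selectivity, secured respectively by the 1,3-dioxygenated diene, the compact cyclopentenone ring and the bulky C5 substituent; the C15 carbonyl is delivered masked as a silyl enol ether, which step 9 relies on.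

Step 9
Reactants: 14 cis-fused ring A/B Diels–Alder adduct
Product: 16 C15 ketone carrying the C4(OTf)=C5(OTBS) enol triflate and 13-OPMB, via bis(enol) triflate 15 (not isolated)
Conditions: KN(SiMe3)2, PhNTf2, THF, −78 °C; then 0.1 M HCl, THF, 0 °C
Reagents that add atoms: N-phenylbis(trifluoromethanesulfonimide), O=S(=O)(N(c1ccccc1)S(=O)(=O)C(F)(F)F)C(F)(F)F
Why: Enolisation of the C4 ketone is possible only towards C5 (C12 is quaternary, C15 is masked as its silyl enol ether), O-sulfonylation of the potassium enolate at low temperature (before a 1,4-silyl shift can set in) gives the enol triflate, and dilute acid then hydrolyses only the electron-rich trimethylsilyl enol ether, the TBS enol ether being deactivated by the vicinal triflate.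

Step 10
Reactants: 16 C15 ketone carrying the C4(OTf)=C5(OTBS) enol triflate and 13-OPMB
Product: 17 C15 tertiary alcohol (15-methyl trans and 15-hydroxyl cis to O13; enol triflate and 13-OPMB retained)
Conditions: AlMe3 (4 equiv), toluene, −20 to 0 °C; Rochelle salt work-up
Reagents that add atoms: trimethylaluminium, C[Al](C)C
Why: 1,2-Addition of methyl to the cyclohexanone: with excess AlMe3 in a hydrocarbon solvent the methyl group is delivered axially (two-aluminium transition state), here from the face of the axial hydrogens at C7 and C13 of the chair with equatorial 13-OPMB, which sets C15 with axial methyl and equatorial hydroxyl cis to O13, while enol triflate and formamide are inert at this temperature.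

Step 11
Reactants: 17 C15 tertiary alcohol with enol triflate and N-allyl group
Product: 19 tricyclic silyl enol ether (ring C closed by the C3–C4 bond; C4=C5 with 5-OTBS; 13-OPMB; 15-OH), via alkyl-9-BBN adduct 18 (not isolated)
Conditions: 9-BBN (2.5 equiv), THF, rt; then PdCl2(dppf), AsPh3, Cs2CO3, DMF/THF/H2O, 50 °C, slow addition (high dilution)
Reagents that add atoms: none
Why: Chemoselective hydroboration of the terminal N-allyl alkene and intramolecular B-alkyl Suzuki–Miyaura coupling with the enol triflate under high dilution form the C3–C4 bond and ring C, ring closure being helped by the quaternary C12 and the planar formamide, which limit the conformations of the two arms.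

Step 12
Reactants: 19 tricyclic silyl enol ether
Product: 20 tricyclic (E)-enone (C3=C4; C5 ketone; 13-OPMB; 15-OH)
Conditions: Pd(OAc)2 (1.2 equiv), MeCN, 40 °C
Reagents that add atoms: none
Why: Saegusa–Ito oxidation: the C4 palladium enolate (divalent palladium) can undergo β-hydride elimination only towards C3 because C12 bears no hydrogen, and the nine-membered ring enforces the ring-cis, that is E, enone geometry.

Step 13
Reactants: 20 tricyclic (E)-enone with 13-OPMB
Product: 21 13,15-diol of the tricyclic (E)-enone
Conditions: DDQ, CH2Cl2/pH 7 buffer, 0 °C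
Reagents that add atoms: none
Why: Oxidative cleavage of the PMB ether by DDQ (hydride abstraction, hydrolysis of the oxocarbenium ion in the wet medium, which also opens any p-methoxybenzylidene acetal formed with the C15 hydroxyl); enone, formamide and tertiary alcohol are not oxidised.

Step 14
Reactants: 21 13,15-diol of the tricyclic (E)-enone
Product: 22 target, (7S,12S,13S,15S,3E)-13,15-diacetoxy N-formyl tricyclic enone
Conditions: Ac2O, DMAP, Et3N, CH2Cl2, 40 °C
Reagents that add atoms: acetic anhydride, CC(=O)OC(C)=O
Why: DMAP-catalysed acyl transfer acetylates the secondary C13 hydroxyl and, on warming, the equatorial tertiary C15 hydroxyl, with no change at either stereocentre.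

Compound list
1 | (S)-4-(tert-butyldimethylsilyloxy)cyclopent-2-en-1-one | O=C1C=C[C@@H](O[Si](C)(C)C(C)(C)C)C1 | starting material
2 | (S)-4-(tert-butyldimethylsilyloxy)-2-iodocyclopent-2-en-1-one | O=C1C(I)=C[C@@H](O[Si](C)(C)C(C)(C)C)C1 | intermediate
3 | N,N-diallylformamide | C=CCN(C=O)CC=C | starting material
4 | 9-[3-(N-allylformamido)propyl]-9-borabicyclo[3.3.1]nonane | O=CN(CC=C)CCCB1C2CCCC1CCC2 | intermediate (not isolated)
5 | (S)-2-[3-(N-allylformamido)propyl]-4-(tert-butyldimethylsilyloxy)cyclopent-2-en-1-one | O=C1C(CCCN(C=O)CC=C)=C[C@@H](O[Si](C)(C)C(C)(C)C)C1 | intermediate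
6 | (4S)-2-[3-(N-allylformamido)propyl]-4-(tert-butyldimethylsilyloxy)-2,3-epoxycyclopentan-1-one, epoxide trans to the silyloxy group | O=C1C[C@H](O[Si](C)(C)C(C)(C)C)[C@H]2O[C@@]12CCCN(C=O)CC=C | intermediate
7 | hydrazone of epoxy ketone 6 | NN=C1C[C@H](O[Si](C)(C)C(C)(C)C)[C@H]2O[C@@]12CCCN(C=O)CC=C | intermediate (not isolated)
8 | (1S,5S)-2-[3-(N-allylformamido)propyl]-5-(tert-butyldimethylsilyloxy)cyclopent-2-en-1-ol (hydroxyl trans to silyloxy) | O[C@H]1C(CCCN(C=O)CC=C)=CC[C@@H]1O[Si](C)(C)C(C)(C)C | intermediate
9 | (S)-2-[3-(N-allylformamido)propyl]-5-(tert-butyldimethylsilyloxy)cyclopent-2-en-1-one | C=CCN(C=O)CCCC1=CC[C@H](O[Si](C)(C)C(C)(C)C)C1=O | intermediate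
10 | but-3-yn-2-one | CC(=O)C#C | starting material
11 | 4-methoxybenzyl alcohol | COc1ccc(CO)cc1 | starting material
12 | (E)-4-[(4-methoxybenzyl)oxy]but-3-en-2-one | COc1ccc(CO/C=C/C(C)=O)cc1 | intermediate
13 | (E)-1-[(4-methoxybenzyl)oxy]-3-(trimethylsilyloxy)buta-1,3-diene | COc1ccc(CO/C=C/C(=C)O[Si](C)(C)C)cc1 | intermediate
14 | Diels–Alder adduct: cis-fused ring A/B ketone (C4=O) with (5S)-OTBS trans to the ring-A bonds at C7 and C12, 3-(N-allylformamido)propyl on C12, PMB-oxy on C13 cis to C4, C14=C15 trimethylsilyl enol ether; C7, C12 and C13 configured as in 22 | COc1ccc(CO[C@H]2C=C(O[Si](C)(C)C)C[C@H]3C[C@H](O[Si](C)(C)C(C)(C)C)C(=O)[C@]32CCCN(C=O)CC=C)cc1 | intermediate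
15 | as 14 with C4–C5 converted into the enol triflate C4(OTf)=C5(OTBS); C14=C15 trimethylsilyl enol ether retained | COc1ccc(CO[C@H]2C=C(O[Si](C)(C)C)C[C@H]3CC(O[Si](C)(C)C(C)(C)C)=C(OS(=O)(=O)C(F)(F)F)[C@]32CCCN(C=O)CC=C)cc1 | intermediate (not isolated)
16 | C15 ketone with C4(OTf)=C5(OTBS) enol triflate, 13-OPMB and 12-[3-(N-allylformamido)propyl] | COc1ccc(CO[C@H]2CC(=O)C[C@H]3CC(O[Si](C)(C)C(C)(C)C)=C(OS(=O)(=O)C(F)(F)F)[C@]32CCCN(C=O)CC=C)cc1 | intermediate
17 | as 16 with C15 bearing methyl (axial, trans to O13) and hydroxyl (equatorial, cis to O13); 15S | COc1ccc(CO[C@H]2C[C@@](C)(O)C[C@H]3CC(O[Si](C)(C)C(C)(C)C)=C(OS(=O)(=O)C(F)(F)F)[C@]32CCCN(C=O)CC=C)cc1 | intermediate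
18 | as 17 with the N-allyl group hydroborated to N-[3-(9-borabicyclo[3.3.1]nonan-9-yl)propyl] | COc1ccc(CO[C@H]2C[C@@](C)(O)C[C@H]3CC(O[Si](C)(C)C(C)(C)C)=C(OS(=O)(=O)C(F)(F)F)[C@]32CCCN(C=O)CCCB4C5CCCC4CCC5)cc1 | intermediate (not isolated)
19 | tricyclic silyl enol ether: ring C closed by the C3–C4 bond, C4=C5 with OTBS on C5, 13-OPMB, 15-OH, N-formyl | COc1ccc(CO[C@H]2C[C@@](C)(O)C[C@H]3CC(O[Si](C)(C)C(C)(C)C)=C4CCCN(C=O)CCC[C@@]432)cc1 | intermediate
20 | tricyclic enone: (E)-C3=C4, C5 ketone, 13-OPMB, 15-OH, N-formyl | COc1ccc(CO[C@H]2C[C@@](C)(O)C[C@H]3CC(=O)/C4=C/CCN(C=O)CCC[C@@]432)cc1 | intermediate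
21 | 13,15-diol of the tricyclic (E)-enone (hydroxyls cis, both equatorial on ring A) | O[C@H]1C[C@@](C)(O)C[C@H]2CC(=O)/C3=C/CCN(C=O)CCC[C@@]321 | intermediate
22 | (7S,12S,13S,15S,3E)-13,15-diacetoxy N-formyl tricyclic enone (CNP0137427.1) | CC(=O)O[C@H]1C[C@@](C)(OC(C)=O)C[C@H]2CC(=O)/C3=C/CCN(C=O)CCC[C@@]321 | target

Total step count: 14. Longest linear sequence: 12 steps (steps 1–5, then 8–14); the diene is made in two steps (6 and 7).

Steps most likely to fail

Step 11. Ring closure may stall because transmetalation to the hindered, electron-rich enol triflate is slow, so that protodeboronation, β-hydride elimination or oligomerisation take over. The fallback forms C2=C3 by metathesis instead of C3–C4 by cross-coupling. It sets out from 17: Stille coupling with tributyl(vinyl)stannane (Pd(PPh3)4, LiCl, THF, 65 °C) gives the C4-vinyl silyloxy diene F1. Ring-closing metathesis with the N-allyl group (second-generation Hoveyda–Grubbs catalyst, toluene, 80 °C, high dilution) gives the cyclic (2Z)-dienol silyl ether F2. HF·pyridine followed by DBU (cat.) removes silicon and brings the double bond into conjugation by protonation at C2, which gives enone 20; the route is rejoined at 20, so step 12 is bypassed as well.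

Step 8. The cycloaddition may fail through low reactivity of the trisubstituted enone, with diene decomposition outrunning addition, or through incomplete discrimination of the two enone faces or of endo against exo approach. Facial leakage would surface as loss of enantiomeric purity once C5 becomes trigonal in step 9. The fallback is a stepwise anionic annulation instead of a pericyclic step. It sets out from 12: LiN(iPr)2 (THF, −78 °C) gives the cross-conjugated lithium dienolate F3, which adds to 9 in a Michael–Michael sequence (C8 to C7, then the C12 enolate to C13 through a lithium-bridged, endo-like array). Quenching the resulting C15 enolate with Me3SiCl gives 14, where the route is rejoined.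

Step 12. Palladation of the tetrasubstituted TBS enol ether may be slow, so that hydrolysis to the saturated C4–H ketone competes. The fallback is halogenation and elimination instead of palladium-mediated dehydrosilylation. It sets out from 19: N-bromosuccinimide (THF, −78 °C) gives the C4 bromo ketone F4 (either C4 epimer), and Li2CO3/LiBr (DMF, 110 °C) eliminates HBr, for which only the C3 hydrogens are available, to give 20, where the route is rejoined.

Further compounds
F1 | step 11 | C4-vinyl analogue of 17 (vinyl in place of the triflate; 2-silyloxy-1,3-diene) | COc1ccc(CO[C@H]2C[C@@](C)(O)C[C@H]3CC(O[Si](C)(C)C(C)(C)C)=C(C=C)[C@]32CCCN(C=O)CC=C)cc1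
F2 | step 11 | tricyclic dienol silyl ether, C5(OTBS)=C4–C3=C2 with (2Z) alkene in ring C | COc1ccc(CO[C@H]2C[C@@](C)(O)C[C@H]3CC(O[Si](C)(C)C(C)(C)C)=C4/C=C\CN(C=O)CCC[C@@]432)cc1
F3 | step 8 | lithium (E)-4-[(4-methoxybenzyl)oxy]buta-1,3-dien-2-olate | [Li+].[O-]C(=C)/C=C/OCc1ccc(OC)cc1
F4 | step 12 | C4-bromo C5-ketone derived from 19 (C4 configuration not controlled) | COc1ccc(CO[C@H]2C[C@@](C)(O)C[C@H]3CC(=O)C4(Br)CCCN(C=O)CCC[C@@]432)cc1
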